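Remark on the chemistry: the key-step precursor is expected to rest as its cyclic hemiketal, a 2-benzyl-2-hydroxybenzofuran-3-one racemic at the hemiketal carbon, and is numbered 8 in that form; the open-chain 1,2-dione 9 is its ring–chain tautomer and the species that cyclises. Compounds 1 and 2 are taken as purchased, and every sulfated intermediate is carried as its sodium salt.

## Analysis of the target

The target (13) is a flavonol: a 4H-chromen-4-one (rings A and C) with a 4-hydroxy-3-methoxyphenyl ring B on C2, hydroxyls on C3 and C5, and a hydrogen sulfate ester on O7. It has no stereocentre, so the task is one of oxidation level and of telling four hydroxyls apart. The aryl sulfate monoester is ionic, turns every later intermediate into a salt, and is hydrolysed by acid, including its own acid form. The 3-hydroxypyranone conjugated with the free 4'-phenol makes the finished flavonol easy to oxidise. The 5-hydroxyl is hydrogen-bonded to the C4 carbonyl and therefore differs from the 7-hydroxyl, but the 3- and 4'-hydroxyls would compete with O7 for a sulfating agent, so the sulfate has to go on while these are absent or masked. The hard part is to close ring C at the flavonol oxidation level, with O3 in place, on a sulfated polyphenol without protecting each hydroxyl. The strategy rests on the 4'-hydroxyl being para to C1', the carbon that carries C2: taking two electrons and two protons from a 4-hydroxybenzyl unit makes the benzylic carbon (the future C2) the electrophilic end of a quinone methide, within reach of an ortho hydroxyl of ring A, so that O1–C2 can be the last skeletal bond formed.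

## Retrosynthetic reasoning

13 from 12. The only change is the exchange of Na+ for H+ on the sulfate. The free hydrogen sulfate is a strong acid that can cleave its own ester, so it is liberated last and cold, and the sodium salt 12 is the real end point of the bond-forming work.

12 from 8. The O1–C2 bond of ring C is cut. It is chosen over C2–C3, C3–C4 or C4–C4a because it is the one bond for which the target supplies its own activating group, the 4'-hydroxyl para to C1'. Opening it and adding two hydrogens gives the 1-(2,6-dihydroxyaryl)-3-arylpropane-1,2-dione 9, in which C3 and C4 are already ketones, so O3 need not be introduced by a peroxide on a sulfated polyphenol. Dione 9 rests as the hemiketal 8. The two ortho hydroxyls of 9 are equivalent, so the closure can give only one constitution, with the 5-hydroxyl free and the sulfate on O7. The forward reaction has to oxidise ring B alone to the quinone methide 10, let a ring A hydroxyl add to give the chroman-3,4-dione 11, and let 11 enolise to 12. The gain is one ring, one bond and the final oxidation in a single operation with no protecting group.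

8 from 6. The C–OH bond at C2 of the benzofuranone is cut. C2 of the 2-benzylbenzofuranone 6 is the α-carbon of a ketone whose enol is an aromatic 3-hydroxybenzofuran, so oxygen can be placed there through the enolate, by way of the hydroperoxide 7. This raises the three-carbon chain to the dione level before the key step; the forward reaction must stop after one oxygenation.

6 from 5. Two hydrogens are taken from the C2–CH2 bond and the benzyl group is put back on the ring B oxygen. In the forward sense one hydrogenation saturates the exocyclic alkene of the aurone 5 and unmasks the phenol that the anode will need, and the sulfate salt has to pass through unchanged.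

5 from 3. The O–S bond is cut. Sulfation is placed on the aurone because only two hydroxyls are free at that point and they differ most there: the 4-hydroxyl is hydrogen-bonded to the C3 carbonyl and flanked by it, the 6-hydroxyl is free and the more acidic. The later 3-hydroxyl of the flavonol does not yet exist and the ring B phenol is a benzyl ether. The pyridinium salt 4 formed first is exchanged to the sodium salt 5.

3 from 1 and 2. The exocyclic C=C bond is cut. An aldol condensation of the active methylene of 1 with the aldehyde 2 joins two purchased pieces that together contain all sixteen carbons of the target and the complete ring A oxygen pattern. The benzyl ether of 2 is the only protecting group of the route and serves only to keep the ring B oxygen out of the sulfation.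

## Alternatives that were turned down

Alternative 1: Ring A is disconnected at C4a–C5 (equivalent to C4a–C8a by symmetry) and unravelled into a tetraketide chain stored as the 4-alkoxy-2-pyrone A2.
- Forward key step: the magnesium alkoxide Mg(OCH2C6H4OMe)2 opens the lactone of A2 at its carbonyl to an ester. The methylene between the two chain ketones, held in the magnesium chelate, attacks that ester carbonyl in a Claisen-type closure, and aromatisation gives the α-benzyloxychalcone A1.
- For it: the folding follows the biosynthetic logic of ring A, and magnesium alkoxide aromatisations of pyrone-masked polyketides have precedent, so on reliability of the key step this alternative is stronger than the anodic closure. O7 is also marked by construction, as the 4-methoxybenzyl ether, and not by a selective sulfation.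
- Against it: ring A is the one part of this target that needs no synthesis, since its oxygen pattern is bought with 1. A2 would take several steps to assemble, and the aldol mode of folding competes with the Claisen mode. After A1, ring C must still be closed oxidatively, one ether removed, the sulfate introduced and two benzyl groups cleaved.
- Comparison: the chosen route gives up precedent for its key step and offers in return six operations, one protecting group, and a ring C formed directly at the flavonol oxidation level.

Alternative 2: The O1–C8a bond is disconnected, with fluorine standing in for oxygen at C8a and at C5.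
- Forward key step: with K2CO3 in DMF the enolate oxygen of the 2,6-difluoroaryl 1,3-diketone A4 displaces an ortho fluoride activated by the adjacent carbonyl and closes ring C as the 5-fluoro-3-benzyloxyflavone A3.
- For it: intramolecular displacement of an ortho fluoride by a diketone enolate is established chromone chemistry, and the two equivalent fluorides exclude regioisomers. Every intermediate is neutral and can be chromatographed, and O7 is distinguished as its methoxymethyl ether. On certainty of the ring closure this alternative is clearly stronger.
- Against it: the remaining fluoride at C5 must then be exchanged for oxygen by an intermolecular displacement on a ring that carries a donating 7-alkoxy group, in competition with conjugate attack of the oxygen nucleophile at C2 and opening of the pyranone. The route also needs fluorinated aromatic building blocks to make two C–O bonds that 1 already contains, and acetal cleavage, sulfation and double debenzylation still follow, which puts it near ten steps.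
- Comparison: the chosen route keeps all ring A oxygens from the start and concentrates its risk in one step; in place of precedent it offers a sequence about half as long with no halogen–oxygen exchange.

Alternative 3: Two bonds of ring C, C3–C4 and O1–C2, are disconnected at once, giving the 2,6-dihydroxybenzaldehyde A6 and the aryl siloxyalkyne A7.
- Forward key step: [Cp*RhCl2]2, a trivalent rhodium precatalyst, with Cu(OAc)2 as terminal oxidant, activates the aldehyde C–H bond under direction of an ortho hydroxyl, inserts the alkyne into the acyl–rhodium bond and closes the C–O bond, giving the chromone A5 with a silyl ether on O3.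
- For it: it is the most convergent plan, forming two bonds and ring C in one step with O3 at the correct oxidation level and the sulfate already in place as a neopentyl diester. Oxidative annulation of salicylaldehydes with ordinary internal alkynes is a known reaction. In convergence it is stronger than the chosen route.
- Against it: a siloxyalkyne is a ketene equivalent, so protonation at carbon by the free phenols of A6 or by the acid released from the copper carboxylate would turn it into an acylating agent before it can insert. The polarised alkyne may also insert in the opposite sense, with the oxygen-bearing carbon bonded to O1, which would give a 2-siloxy-3-aryl chromone. A6 and A7 each need several steps, and at the end the neopentyl group must be removed from the sulfate by a hot nucleophile on a free polyphenol, besides two desilylations.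
- Comparison: both key steps lack direct precedent; the chosen route offers stable salt intermediates, no precious metal, no sensitive ynol ether, and a sulfate that needs no deprotection.

Key step: step 5

## Route

Step 1
Reactants: 1 4,6-dihydroxy-1-benzofuran-3(2H)-one; 2 4-(benzyloxy)-3-methoxybenzaldehyde
Product: 3 (Z)-2-[4-(benzyloxy)-3-methoxybenzylidene]-4,6-dihydroxy-1-benzofuran-3(2H)-one
Conditions: KOH (50% aq.), MeOH, 65 °C; then 2 M HCl, 0 °C
Reagents that add atoms: none
Why: Base-mediated aldol condensation (aurone synthesis): the C2 methylene of 1, flanked by the ketone and the ring oxygen, condenses with the non-enolisable aldehyde 2 and loses water. The Z alkene, with the aryl group on the side of the ring oxygen, is the thermodynamic isomer and should form selectively.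

Step 2
Reactants: 3 (Z)-2-[4-(benzyloxy)-3-methoxybenzylidene]-4,6-dihydroxy-1-benzofuran-3(2H)-one
Product: 5 sodium (Z)-2-[4-(benzyloxy)-3-methoxybenzylidene]-4-hydroxy-3-oxo-2,3-dihydro-1-benzofuran-6-yl sulfate, via pyridinium aurone 6-sulfate 4 (not isolated)
Conditions: SO3·pyridine (1.2 equiv), pyridine, 0 °C to rt; then NaHCO3 aq.; C18 chromatography
Reagents that add atoms: sulfur trioxide pyridine complex, O=S(=O)=O.c1ccncc1; sodium hydrogen carbonate, [Na+].OC([O-])=O
Why: O-sulfation of a phenol with a sulfur trioxide–amine complex. The 4-hydroxyl is tied to the C3 carbonyl by a hydrogen bond and is hindered, whereas the 6-hydroxyl is free and is the vinylogous acid para to the acyl carbon, so a slight excess of reagent should go to O6; ring B is capped as its benzyl ether and the alkene is inert.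

Step 3
Reactants: 5 sodium (Z)-2-[4-(benzyloxy)-3-methoxybenzylidene]-4-hydroxy-3-oxo-2,3-dihydro-1-benzofuran-6-yl sulfate
Product: 6 sodium 4-hydroxy-2-(4-hydroxy-3-methoxybenzyl)-3-oxo-2,3-dihydro-1-benzofuran-6-yl sulfate (racemic at C2)
Conditions: H2 (1 atm), Pd/C, MeOH, rt; filtered under argon and used at once
Reagents that add atoms: none
Why: Heterogeneous hydrogenation saturates the exocyclic enone alkene and hydrogenolysis removes the benzyl ether in the same operation; an aryl sulfate salt and a chelated aryl ketone tolerate these conditions. C2 becomes a stereocentre, formed racemic and enolisable, which is of no consequence because it is oxygenated next and is sp2 in the target.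

Step 4
Reactants: 6 sodium 4-hydroxy-2-(4-hydroxy-3-methoxybenzyl)-3-oxo-2,3-dihydro-1-benzofuran-6-yl sulfate
Product: 8 sodium 2,4-dihydroxy-2-(4-hydroxy-3-methoxybenzyl)-3-oxo-2,3-dihydro-1-benzofuran-6-yl sulfate (racemic hemiketal), via C2 hydroperoxide 7 (not isolated)
Conditions: O2 (1 atm), NaOt-Bu (3.2 equiv), P(OEt)3, DMF–t-BuOH, −20 °C; then NaH2PO4 aq.; C18 chromatography
Reagents that add atoms: dioxygen, O=O
Why: Enolate autoxidation with in situ phosphite reduction, the α-hydroxylation of a ketone with a tertiary α-C–H: the C2–H of 6 is unusually acidic because its enolate is an aromatic benzofuran-3-olate, which should take up O2 at C2 to give 7. P(OEt)3 reduces 7 to the alcohol before it can fragment; the new quaternary hemiketal centre is racemic and labile through ring–chain tautomerism, which does not matter.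

Step 5
Reactants: 8 sodium 2,4-dihydroxy-2-(4-hydroxy-3-methoxybenzyl)-3-oxo-2,3-dihydro-1-benzofuran-6-yl sulfate
Product: 12 sodium 3,5-dihydroxy-2-(4-hydroxy-3-methoxyphenyl)-4-oxo-4H-chromen-7-yl sulfate, via open-chain 1,2-dione 9 (not isolated), via quinone methide 10 (not isolated), via chroman-3,4-dione 11 (not isolated)
Conditions: graphite anode, Pt cathode, undivided narrow-gap flow cell, controlled anode potential (set at the foot of the first wave of 8 by cyclic voltammetry), 2,6-lutidine (2 equiv), HFIP–MeCN, no added electrolyte, rt, partial conversion per pass with recycle of 8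
Reagents that add atoms: none
Why: Proposed new method: the guaiacyl phenol of 8, para-substituted by the benzylic CH2, should give up two electrons and two protons (to 2,6-lutidine) at the carbon anode, and since hemiketal 8 and open dione 9 interconvert by ring–chain tautomerism the oxidation funnels into quinone methide 10, whose exocyclic carbon is the future C2 of the flavonol. An ortho hydroxyl of ring A then adds to that carbon, ring B rearomatises to give 11, and the C2–H of 11, flanked by the aryl group and the C3 ketone, enolises to the aromatic 3-hydroxypyranone of 12, so O3 is inherited from the dione and no oxygen has to be added. The closest known reaction types are the anodic or quinone-mediated oxidation of 4-alkylphenols to para-quinone methides with intramolecular capture by a hydroxyl group, as in closures of 1-(2-hydroxyaryl)-3-(4-hydroxyaryl)propanes to flavans, and the Auwers ring expansion of aurone dibromides, which passes through a 1-(2-hydroxyaryl)-3-arylpropane-1,2-dione carrying a leaving group on C3; generating that cation equivalent electrochemically from a phenol has not been described. Ring C closes by O1–C2 bond formation in a 6-exo-trig mode, the breaking C2=C1' bond lying outside the new ring, whereas the competing 5-exo addition of the same hydroxyl to the C3 carbonyl (flavonol numbering) only re-forms a hemiketal reversibly and the six-membered product is drained by enolisation. No stereocentre survives, since C2 of 11 forms as a racemate and becomes sp2 in 12, and the two ortho hydroxyls of 9 are equivalent, so only one constitution can result. The step needs oxidation at ring B in preference to ring A, which the acyl and sulfate substituents of ring A should secure by making it poorer in electrons than the 4-alkyl-2-methoxyphenol. It also needs 12, itself an easily oxidised 3-hydroxyflavone with a free 4'-phenol, to escape further oxidation, which is why the potential is held at the foot of the first wave of 8 and the solution leaves the cell after a short residence time at partial conversion. The weakly nucleophilic, strongly hydrogen-bonding HFIP should keep solvent capture of 10 reversible, and the sulfate anion with lutidinium should supply the conductivity.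

Step 6
Reactants: 12 sodium 3,5-dihydroxy-2-(4-hydroxy-3-methoxyphenyl)-4-oxo-4H-chromen-7-yl sulfate
Product: 13 3,5-dihydroxy-2-(4-hydroxy-3-methoxyphenyl)-4-oxo-4H-chromen-7-yl hydrogen sulfate
Conditions: Dowex 50WX8 (H+ form), H2O–MeOH, 0–4 °C; immediate freeze-drying
Reagents that add atoms: none
Why: Cation exchange on a sulfonic acid resin replaces Na+ by H+ without touching any covalent bond. The free aryl hydrogen sulfate can hydrolyse under its own acidity, hence cold elution and freeze-drying without warming.

## Compound list

1 | 4,6-dihydroxy-1-benzofuran-3(2H)-one | O=C1COc2cc(O)cc(O)c12 | starting material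
2 | 4-(benzyloxy)-3-methoxybenzaldehyde | COc1cc(C=O)ccc1OCc1ccccc1 | starting material
3 | (Z)-2-[4-(benzyloxy)-3-methoxybenzylidene]-4,6-dihydroxy-1-benzofuran-3(2H)-one | COc1cc(/C=C2\Oc3cc(O)cc(O)c3C2=O)ccc1OCc1ccccc1 | intermediate
4 | pyridinium (Z)-2-[4-(benzyloxy)-3-methoxybenzylidene]-4-hydroxy-3-oxo-2,3-dihydro-1-benzofuran-6-yl sulfate (formed in the flask in step 2) | c1cc[nH+]cc1.COc1cc(/C=C2\Oc3cc(OS(=O)(=O)[O-])cc(O)c3C2=O)ccc1OCc1ccccc1 | intermediate
5 | sodium (Z)-2-[4-(benzyloxy)-3-methoxybenzylidene]-4-hydroxy-3-oxo-2,3-dihydro-1-benzofuran-6-yl sulfate | [Na+].COc1cc(/C=C2\Oc3cc(OS(=O)(=O)[O-])cc(O)c3C2=O)ccc1OCc1ccccc1 | intermediate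
6 | sodium 4-hydroxy-2-(4-hydroxy-3-methoxybenzyl)-3-oxo-2,3-dihydro-1-benzofuran-6-yl sulfate, racemic at C2 | [Na+].COc1cc(CC2Oc3cc(OS(=O)(=O)[O-])cc(O)c3C2=O)ccc1O | intermediate
7 | sodium 2-hydroperoxy-4-hydroxy-2-(4-hydroxy-3-methoxybenzyl)-3-oxo-2,3-dihydro-1-benzofuran-6-yl sulfate, racemic (formed in the flask in step 4) | [Na+].COc1cc(CC2(OO)Oc3cc(OS(=O)(=O)[O-])cc(O)c3C2=O)ccc1O | intermediate
8 | sodium 2,4-dihydroxy-2-(4-hydroxy-3-methoxybenzyl)-3-oxo-2,3-dihydro-1-benzofuran-6-yl sulfate, racemic hemiketal (ring tautomer of 9) | [Na+].COc1cc(CC2(O)Oc3cc(OS(=O)(=O)[O-])cc(O)c3C2=O)ccc1O | intermediate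
9 | sodium 3,5-dihydroxy-4-[3-(4-hydroxy-3-methoxyphenyl)-2-oxopropanoyl]phenyl sulfate (chain tautomer of 8, formed in the flask in step 5) | [Na+].COc1cc(CC(=O)C(=O)c2c(O)cc(OS(=O)(=O)[O-])cc2O)ccc1O | intermediate
10 | sodium 3,5-dihydroxy-4-[3-(3-methoxy-4-oxocyclohexa-2,5-dien-1-ylidene)-2-oxopropanoyl]phenyl sulfate, geometry of the exocyclic alkene not fixed (formed in the flask in step 5) | [Na+].COC1=CC(=CC(=O)C(=O)c2c(O)cc(OS(=O)(=O)[O-])cc2O)C=CC1=O | intermediate
11 | sodium 5-hydroxy-2-(4-hydroxy-3-methoxyphenyl)-3,4-dioxo-3,4-dihydro-2H-chromen-7-yl sulfate, racemic (formed in the flask in step 5) | [Na+].COc1cc(C2Oc3cc(OS(=O)(=O)[O-])cc(O)c3C(=O)C2=O)ccc1O | intermediate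
12 | sodium 3,5-dihydroxy-2-(4-hydroxy-3-methoxyphenyl)-4-oxo-4H-chromen-7-yl sulfate | [Na+].COc1cc(-c2oc3cc(OS(=O)(=O)[O-])cc(O)c3c(=O)c2O)ccc1O | intermediate
13 | 3,5-dihydroxy-2-(4-hydroxy-3-methoxyphenyl)-4-oxo-4H-chromen-7-yl hydrogen sulfate | COc1cc(-c2oc3cc(OS(=O)(=O)O)cc(O)c3c(=O)c2O)ccc1O | target

## Step count and least certain steps

Total step count: 6. Longest linear sequence: 6 steps (from 1 or 2 to 13).

Step 5 (key step). The most likely failure is further oxidation of the product at the anode, because 12 may be oxidised at a potential close to or below that of 8. Other risks are oxidation that starts on ring A, capture of the quinone methide by solvent or by a second molecule with fouling of the anode, and cathodic reduction of the dione if proton reduction at Pt is not fast enough. The fallback builds the flavonol by known chemistry and sets out from 2: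
- Pinnick oxidation of 2 (NaClO2, NaH2PO4, 2-methyl-2-butene) should give 4-(benzyloxy)-3-methoxybenzoic acid F1, which is dehydrated with dicyclohexylcarbodiimide to 4-(benzyloxy)-3-methoxybenzoic anhydride F2.
- Houben–Hoesch acylation of purchased phloroglucinol with purchased benzyloxyacetonitrile (HCl, ZnCl2, then hot water) gives 2-(benzyloxy)-1-(2,4,6-trihydroxyphenyl)ethan-1-one F3.
- Allan–Robinson condensation of F3 with F2 and the sodium salt of F1 at about 170 °C, followed by KOH in aqueous ethanol to cleave the aroyl esters, gives 3-(benzyloxy)-2-[4-(benzyloxy)-3-methoxyphenyl]-5,7-dihydroxy-4H-chromen-4-one F4.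
- SO3·pyridine sulfates the unchelated 7-hydroxyl and NaHCO3 gives sodium 3-(benzyloxy)-2-[4-(benzyloxy)-3-methoxyphenyl]-5-hydroxy-4-oxo-4H-chromen-7-yl sulfate F5.
- H2 over Pd/C removes both benzyl ethers and comes back to the route at 12.

Step 4. The likely failures are a second oxygenation at the benzylic methylene through the enolate of the opened dione, cleavage of the C2–C3 bond by the hydroperoxide before the phosphite intercepts it, and slow oxidation of the phenolates. The fallback avoids the enolisable ketone and sets out from 5: Weitz–Scheffer epoxidation of the aurone alkene (H2O2, NaOH, MeOH–H2O, 0 °C) should give sodium 3'-[4-(benzyloxy)-3-methoxyphenyl]-4-hydroxy-3-oxo-3H-spiro[1-benzofuran-2,2'-oxiran]-6-yl sulfate F6 as a racemate. Hydrogenolysis over Pd/C (H2, MeOH) then cleaves the benzylic C–O bond of the epoxide together with the benzyl ether and comes back to the route at 8, bypassing 6 and 7.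

Step 2. The likely failures are sulfation of both ring A hydroxyls or of the chelated one, and losses on purifying a polar salt. The fallback carries the sulfate as a neutral diester and sets out from 3: 2,2,2-trichloroethyl chlorosulfate with Et3N and 4-dimethylaminopyridine in THF should give (Z)-2-[4-(benzyloxy)-3-methoxybenzylidene]-4-hydroxy-3-oxo-2,3-dihydro-1-benzofuran-6-yl 2,2,2-trichloroethyl sulfate F7, which can be separated from isomers on silica. Transfer hydrogenation (Pd/C, HCO2NH4, MeOH) cleaves the trichloroethyl group, saturates the alkene and removes the benzyl ether to give ammonium 4-hydroxy-2-(4-hydroxy-3-methoxybenzyl)-3-oxo-2,3-dihydro-1-benzofuran-6-yl sulfate F8. Treatment with NaHCO3 and evaporation exchanges the cation and comes back to the route at 6.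

Step 6. The likely failure is hydrolysis of the sulfate ester, catalysed by the free acid itself as the eluate is concentrated. The fallback sets out from 12 and avoids water and resin: one equivalent of anhydrous HCl in cold MeCN–MeOH protonates the sulfate, the precipitated NaCl is filtered off and the solvent is removed cold to reach 13. It makes no new compound.

## Further compounds

F1 | step 5 | 4-(benzyloxy)-3-methoxybenzoic acid | COc1cc(C(=O)O)ccc1OCc1ccccc1
F2 | step 5 | 4-(benzyloxy)-3-methoxybenzoic anhydride | COc1cc(C(=O)OC(=O)c2ccc(OCc3ccccc3)c(OC)c2)ccc1OCc1ccccc1
F3 | step 5 | 2-(benzyloxy)-1-(2,4,6-trihydroxyphenyl)ethan-1-one | O=C(COCc1ccccc1)c1c(O)cc(O)cc1O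
F4 | step 5 | 3-(benzyloxy)-2-[4-(benzyloxy)-3-methoxyphenyl]-5,7-dihydroxy-4H-chromen-4-one | COc1cc(-c2oc3cc(O)cc(O)c3c(=O)c2OCc2ccccc2)ccc1OCc1ccccc1
F5 | step 5 | sodium 3-(benzyloxy)-2-[4-(benzyloxy)-3-methoxyphenyl]-5-hydroxy-4-oxo-4H-chromen-7-yl sulfate | [Na+].COc1cc(-c2oc3cc(OS(=O)(=O)[O-])cc(O)c3c(=O)c2OCc2ccccc2)ccc1OCc1ccccc1
F6 | step 4 | sodium 3'-[4-(benzyloxy)-3-methoxyphenyl]-4-hydroxy-3-oxo-3H-spiro[1-benzofuran-2,2'-oxiran]-6-yl sulfate, racemic, relative configuration not fixed | [Na+].COc1cc(C2OC23Oc2cc(OS(=O)(=O)[O-])cc(O)c2C3=O)ccc1OCc1ccccc1
F7 | step 2 | (Z)-2-[4-(benzyloxy)-3-methoxybenzylidene]-4-hydroxy-3-oxo-2,3-dihydro-1-benzofuran-6-yl 2,2,2-trichloroethyl sulfate | COc1cc(/C=C2\Oc3cc(OS(=O)(=O)OCC(Cl)(Cl)Cl)cc(O)c3C2=O)ccc1OCc1ccccc1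
F8 | step 2 | ammonium 4-hydroxy-2-(4-hydroxy-3-methoxybenzyl)-3-oxo-2,3-dihydro-1-benzofuran-6-yl sulfate, racemic at C2 | [NH4+].COc1cc(CC2Oc3cc(OS(=O)(=O)[O-])cc(O)c3C2=O)ccc1O
F0 | step 6 | none | none
A1 | alternative 1 | (Z)-2-(benzyloxy)-3-(4-benzyloxy-3-methoxyphenyl)-1-{2,6-dihydroxy-4-[(4-methoxybenzyl)oxy]phenyl}prop-2-en-1-one | COc1ccc(COc2cc(O)c(C(=O)/C(OCc3ccccc3)=C/c3ccc(OCc4ccccc4)c(OC)c3)c(O)c2)cc1
A2 | alternative 1 | 6-[(3Z)-3-(benzyloxy)-4-(4-benzyloxy-3-methoxyphenyl)-2-oxobut-3-en-1-yl]-4-[(4-methoxybenzyl)oxy]-2H-pyran-2-one | COc1ccc(COc2cc(CC(=O)/C(OCc3ccccc3)=C/c3ccc(OCc4ccccc4)c(OC)c3)oc(=O)c2)cc1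
A3 | alternative 2 | 3-(benzyloxy)-2-(4-benzyloxy-3-methoxyphenyl)-5-fluoro-7-(methoxymethoxy)-4H-chromen-4-one | COCOc1cc(F)c2c(=O)c(OCc3ccccc3)c(-c3ccc(OCc4ccccc4)c(OC)c3)oc2c1
A4 | alternative 2 | 2-(benzyloxy)-1-(4-benzyloxy-3-methoxyphenyl)-3-[2,6-difluoro-4-(methoxymethoxy)phenyl]propane-1,3-dione, racemic | COCOc1cc(F)c(C(=O)C(OCc2ccccc2)C(=O)c2ccc(OCc3ccccc3)c(OC)c2)c(F)c1
A5 | alternative 3 | 5-hydroxy-2-[3-methoxy-4-(triisopropylsilyloxy)phenyl]-4-oxo-3-(triisopropylsilyloxy)-4H-chromen-7-yl neopentyl sulfate | COc1cc(-c2oc3cc(OS(=O)(=O)OCC(C)(C)C)cc(O)c3c(=O)c2O[Si](C(C)C)(C(C)C)C(C)C)ccc1O[Si](C(C)C)(C(C)C)C(C)C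
A6 | alternative 3 | 4-formyl-3,5-dihydroxyphenyl neopentyl sulfate | CC(C)(C)COS(=O)(=O)Oc1cc(O)c(C=O)c(O)c1
A7 | alternative 3 | triisopropyl({[3-methoxy-4-(triisopropylsilyloxy)phenyl]ethynyl}oxy)silane | COc1cc(C#CO[Si](C(C)C)(C(C)C)C(C)C)ccc1O[Si](C(C)C)(C(C)C)C(C)C
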